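**Retrosynthetic overview**
1. Target 20 ← one-pot cleavage of the aryl TBS ether and methyl ester of chromene ester 19.
2. Pyran ring (the only ring formed; the arene comes from methylhydroquinone) and the C2 stereocentre ← enantioconvergent, chiral-acid-catalysed dehydrative cyclisation of racemic o-hydroxybenzyl allylic alcohol 18 (the new step).
3. 18 ← aryllithium from bromophenol 5 + C20 enal 17 (forms the C4–C4a bond).
4. 17 ← Still–Gennari olefination (sets the Z-enoate) of trisnor-farnesyl aldehyde 14 with α-homoprenyl phosphonate 8; 14 ← (E,E)-farnesol by terminal-olefin cleavage.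

Assumption 1: per the SMILES, the enoic acid C=C has CO2H cis to the chain leading to the chromene (2Z by CIP), the chain C(Me)=CH is E, and C2 is R.
Assumption 2: the new catalyst is used as the enantiomer that delivers (R)-19.

**Route**

Step 1
Reactants: 1, 2-methylbenzene-1,4-diol (methylhydroquinone)
Product: 3, 4-[(tert-butyldimethylsilyl)oxy]-2-methylphenol
Conditions: TBSCl (1.0 equiv), imidazole, DMF, −10 → 0 °C
Reagents that add atoms: 2, tert-butyldimethylsilyl chloride, CC(C)(C)[Si](C)(C)Cl
Why: Selective O-silylation of the less hindered 4-OH (the 1-OH is flanked by the ortho methyl); the minor regioisomer and bis-ether are removed by chromatography.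

Step 2
Reactants: 3
Product: 5, 2-bromo-4-[(tert-butyldimethylsilyl)oxy]-6-methylphenol
Conditions: NBS (1.0 equiv), i-Pr2NH (10 mol%), CH2Cl2, −20 → 0 °C
Reagents that add atoms: 4, N-bromosuccinimide, O=C1CCC(=O)N1Br
Why: Amine-mediated ortho-selective electrophilic bromination of a phenol; the free OH out-directs the bulky, weaker-donor OTBS, and the only free ortho position is C6.

Step 3
Reactants: 6, methyl 2-[bis(2,2,2-trifluoroethoxy)phosphoryl]acetate; 7, 5-bromo-2-methylpent-2-ene
Product: 8, methyl 2-[bis(2,2,2-trifluoroethoxy)phosphoryl]-6-methylhept-5-enoate (racemic)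
Conditions: NaH, DMF, 0 °C; then 7, NaI (cat.), 0 → 45 °C
Reagents that add atoms: none (both partners are listed as reactants)
Why: SN2 C-alkylation of the stabilised phosphonoacetate anion by a primary homoallylic halide (in situ Finkelstein), with non-nucleophilic NaH sparing the trifluoroethyl phosphonate esters.

Step 4
Reactants: 9, (2E,6E)-farnesol
Product: 11, tert-butyl(diphenyl){[(2E,6E)-3,7,11-trimethyldodeca-2,6,10-trien-1-yl]oxy}silane
Conditions: TBDPSCl, imidazole, CH2Cl2, 0 °C → rt
Reagents that add atoms: 10, tert-butyldiphenylsilyl chloride, CC(C)(C)[Si](Cl)(c1ccccc1)c1ccccc1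
Why: Standard silylation of a primary allylic alcohol; TBDPS survives the base, periodate and KHMDS steps that follow.

Step 5
Reactants: 11
Product: 12, (6E,10E)-3-bromo-12-[(tert-butyldiphenylsilyl)oxy]-2,6,10-trimethyldodeca-6,10-dien-2-ol (racemic)
Conditions: NBS (1.1 equiv), THF/H2O (2:1), 0 °C
Reagents that add atoms: 4, N-bromosuccinimide, O=C1CCC(=O)N1Br (Br); water, O (OH)
Why: van Tamelen terminal-selective bromohydrin formation, with Markovnikov opening of the bromonium ion at the most exposed, most electron-rich terminal olefin of the coiled polyene in aqueous medium.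

Step 6
Reactants: 12
Product: 13, tert-butyl{[(2E,6E)-9-(3,3-dimethyloxiran-2-yl)-3,7-dimethylnona-2,6-dien-1-yl]oxy}diphenylsilane (racemic)
Conditions: K2CO3, MeOH, rt
Reagents that add atoms: none
Why: Intramolecular Williamson closure of the bromohydrin to the terminal epoxide; the epoxide stereocentre is irrelevant because it is destroyed in the next step.

Step 7
Reactants: 13
Product: 14, (4E,8E)-10-[(tert-butyldiphenylsilyl)oxy]-4,8-dimethyldeca-4,8-dienal
Conditions: H5IO6, THF/H2O, 0 °C (acetone is lost)
Reagents that add atoms: water, O (the aldehyde oxygen comes from the epoxide oxygen or from water via the transient diol)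
Why: Periodic acid hydrolysis and glycol cleavage of the trisubstituted epoxide gives the trisnor aldehyde without touching the two internal E-olefins or the silyl ether.

Step 8
Reactants: 14; 8
Product: 15, methyl (2Z,6E,10E)-12-[(tert-butyldiphenylsilyl)oxy]-6,10-dimethyl-2-(4-methylpent-3-en-1-yl)dodeca-2,6,10-trienoate
Conditions: 8, KHMDS, 18-crown-6, THF, −78 °C; then 14, −78 °C
Reagents that add atoms: none (both partners are listed as reactants)
Why: Still–Gennari olefination, in which fast, irreversible elimination from the kinetic adduct of the trifluoroethyl phosphonate under dissociating conditions places CO2Me cis to the new chain (2Z).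

Step 9
Reactants: 15
Product: 16, methyl (2Z,6E,10E)-12-hydroxy-6,10-dimethyl-2-(4-methylpent-3-en-1-yl)dodeca-2,6,10-trienoate
Conditions: TBAF, AcOH (1:1), THF, 0 °C → rt
Reagents that add atoms: none
Why: Fluoride desilylation, buffered with AcOH so the hindered methyl enoate is not hydrolysed or isomerised.

Step 10
Reactants: 16
Product: 17, methyl (2Z,6E,10E)-6,10-dimethyl-2-(4-methylpent-3-en-1-yl)-12-oxododeca-2,6,10-trienoate
Conditions: MnO2 (excess), CH2Cl2, rt
Reagents that add atoms: none
Why: Chemoselective MnO2 oxidation of the allylic alcohol to the (E)-enal with retention of olefin geometry.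

Step 11
Reactants: 5 (1.5 equiv); 17
Product: 18, methyl (2Z,6E,10E)-12-{5-[(tert-butyldimethylsilyl)oxy]-2-hydroxy-3-methylphenyl}-12-hydroxy-6,10-dimethyl-2-(4-methylpent-3-en-1-yl)dodeca-2,6,10-trienoate (racemic at C12)
Conditions: 5, MeLi (1 equiv per 5) then t-BuLi (2 equiv per 5), THF, −78 °C; then 17, −78 °C; pH 7 buffer quench; used quickly (Et3N-deactivated silica)
Reagents that add atoms: none (both partners are listed as reactants)
Why: Br–Li exchange on the lithium phenoxide and 1,2-addition of the aryllithium to the β,β-disubstituted enal at −78 °C, where the aldehyde reacts far faster than the hindered conjugated ester; the new carbinol centre is deliberately left racemic because it is erased in step 12.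

Step 12
Reactants: 18
Product: 19, methyl (2Z,6E)-9-{(2R)-6-[(tert-butyldimethylsilyl)oxy]-2,8-dimethyl-2H-chromen-2-yl}-6-methyl-2-(4-methylpent-3-en-1-yl)nona-2,6-dienoate
Conditions: cat-A (5 mol%), 5 Å MS, toluene, −40 °C, dark; Et3N quench. cat-A is a confined imino-imidodiphosphate Brønsted acid (enantiomer chosen for the R configuration of 19): two homochiral 3,3'-bis(2,4,6-triethylphenyl)-BINOL phosphorus units joined through an acidic N–H, one P=O and one P=N–SO2CF3.
Reagents that add atoms: none (water is lost)
Why: Proposed new method: an enantioconvergent Brønsted-acid-catalysed dehydrative cyclisation (asymmetric intramolecular SN1′ allylic etherification, equivalent to a catalyst-controlled oxa-6π electrocyclisation) in which cat-A ionises the doubly activated benzylic/allylic carbinol, erasing its racemic centre to give an (E)-vinyl o-quinone methide/allyl cation held as a hydrogen-bonded contact ion pair in the chiral pocket, so the phenolic oxygen closes on one face of the Me/CH2R-substituted terminus (retained E geometry turns face selection into R at C2) while the moderate acidity and low temperature leave the isolated olefins, enoate and aryl silyl ether untouched; the closest known reaction type is chiral N-triflylphosphoramide-catalysed intramolecular allylic substitution of o-hydroxybenzyl allylic alcohols to 2-aryl-2H-chromenes via chiral contact ion pairs, and what is new is a purely aliphatic terminus (methyl versus primary alkyl) on a polyene substrate, hence the confined catalyst.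

Step 13
Reactants: 19
Product: 20, (R)-sargachromenol, (2Z,6E)-9-[(2R)-6-hydroxy-2,8-dimethyl-2H-chromen-2-yl]-6-methyl-2-(4-methylpent-3-en-1-yl)nona-2,6-dienoic acid
Conditions: LiOH·H2O (10 equiv), degassed THF/MeOH/H2O (3:1:1), 45 °C, Ar, dark; then aq. citric acid to pH 4 at 0 °C
Reagents that add atoms: lithium hydroxide/water, [Li+].[OH-] (O of the CO2H)
Why: Saponification of the methyl ester with concurrent hydroxide cleavage of the base-labile aryl silyl ether; the quaternary ether stereocentre and the olefin geometries are not affected by base, and air and light are excluded because the chromenol oxidises and 2H-chromenes ring-open photochemically.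

**Compound list**
1 | 2-methylbenzene-1,4-diol | Cc1cc(O)ccc1O | starting material
2 | tert-butyldimethylsilyl chloride | CC(C)(C)[Si](C)(C)Cl | starting material (reagent)
3 | 4-[(tert-butyldimethylsilyl)oxy]-2-methylphenol | Cc1cc(O[Si](C)(C)C(C)(C)C)ccc1O | intermediate
4 | N-bromosuccinimide | O=C1CCC(=O)N1Br | starting material (reagent)
5 | 2-bromo-4-[(tert-butyldimethylsilyl)oxy]-6-methylphenol | Cc1cc(O[Si](C)(C)C(C)(C)C)cc(Br)c1O | intermediate
6 | methyl 2-[bis(2,2,2-trifluoroethoxy)phosphoryl]acetate | COC(=O)CP(=O)(OCC(F)(F)F)OCC(F)(F)F | starting material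
7 | 5-bromo-2-methylpent-2-ene | CC(C)=CCCBr | starting material
8 | methyl 2-[bis(2,2,2-trifluoroethoxy)phosphoryl]-6-methylhept-5-enoate (racemic) | COC(=O)C(CCC=C(C)C)P(=O)(OCC(F)(F)F)OCC(F)(F)F | intermediate
9 | (2E,6E)-farnesol | CC(C)=CCC/C(C)=C/CC/C(C)=C/CO | starting material
10 | tert-butyldiphenylsilyl chloride | CC(C)(C)[Si](Cl)(c1ccccc1)c1ccccc1 | starting material (reagent)
11 | (2E,6E)-farnesyl TBDPS ether | CC(C)=CCC/C(C)=C/CC/C(C)=C/CO[Si](c1ccccc1)(c1ccccc1)C(C)(C)C | intermediate
12 | (6E,10E)-3-bromo-12-[(tert-butyldiphenylsilyl)oxy]-2,6,10-trimethyldodeca-6,10-dien-2-ol (racemic) | CC(C)(O)C(Br)CC/C(C)=C/CC/C(C)=C/CO[Si](c1ccccc1)(c1ccccc1)C(C)(C)C | intermediate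
13 | tert-butyl{[(2E,6E)-9-(3,3-dimethyloxiran-2-yl)-3,7-dimethylnona-2,6-dien-1-yl]oxy}diphenylsilane (racemic) | CC1(C)OC1CC/C(C)=C/CC/C(C)=C/CO[Si](c1ccccc1)(c1ccccc1)C(C)(C)C | intermediate
14 | (4E,8E)-10-[(tert-butyldiphenylsilyl)oxy]-4,8-dimethyldeca-4,8-dienal | O=CCC/C(C)=C/CC/C(C)=C/CO[Si](c1ccccc1)(c1ccccc1)C(C)(C)C | intermediate
15 | methyl (2Z,6E,10E)-12-[(tert-butyldiphenylsilyl)oxy]-6,10-dimethyl-2-(4-methylpent-3-en-1-yl)dodeca-2,6,10-trienoate | COC(=O)/C(CCC=C(C)C)=C\CC/C(C)=C/CC/C(C)=C/CO[Si](c1ccccc1)(c1ccccc1)C(C)(C)C | intermediate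
16 | methyl (2Z,6E,10E)-12-hydroxy-6,10-dimethyl-2-(4-methylpent-3-en-1-yl)dodeca-2,6,10-trienoate | COC(=O)/C(CCC=C(C)C)=C\CC/C(C)=C/CC/C(C)=C/CO | intermediate
17 | methyl (2Z,6E,10E)-6,10-dimethyl-2-(4-methylpent-3-en-1-yl)-12-oxododeca-2,6,10-trienoate | COC(=O)/C(CCC=C(C)C)=C\CC/C(C)=C/CC/C(C)=C/C=O | intermediate
18 | methyl (2Z,6E,10E)-12-{5-[(tert-butyldimethylsilyl)oxy]-2-hydroxy-3-methylphenyl}-12-hydroxy-6,10-dimethyl-2-(4-methylpent-3-en-1-yl)dodeca-2,6,10-trienoate (racemic at C12) | COC(=O)/C(CCC=C(C)C)=C\CC/C(C)=C/CC/C(C)=C/C(O)c1cc(O[Si](C)(C)C(C)(C)C)cc(C)c1O | intermediate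
19 | methyl (2Z,6E)-9-{(2R)-6-[(tert-butyldimethylsilyl)oxy]-2,8-dimethyl-2H-chromen-2-yl}-6-methyl-2-(4-methylpent-3-en-1-yl)nona-2,6-dienoate | COC(=O)/C(CCC=C(C)C)=C\CC/C(C)=C/CC[C@]1(C)C=Cc2cc(O[Si](C)(C)C(C)(C)C)cc(C)c2O1 | intermediate
20 | (R)-sargachromenol | CC(C)=CCC/C(=C/CC/C(C)=C/CC[C@]1(C)C=Cc2cc(O)cc(C)c2O1)C(=O)O | target

**Totals**
Total step count: 13.
Longest linear sequence: 10 steps (steps 4–13, from farnesol).

**Three steps most likely to fail, with fallbacks**
1. Step 12 (proposed new enantioconvergent cyclisation): enantioselectivity may be low, or a racemic background closure may compete. Fallback (known chemistry): condense phenol 3 directly with enal 17 by the phenylboronic acid/acetic acid chromenylation (toluene, reflux) to give racemic 19, resolve by preparative chiral SFC on a polysaccharide phase, and assign the (R)-enantiomer by optical rotation/ECD against the natural product.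
2. Step 8 (Still–Gennari with the α-branched phosphonate): Z/E selectivity or conversion may be poor, and making 8 in step 3 may suffer from over-alkylation. Fallback: fix the geometry by syn-addition instead. Convert 14 to the terminal alkyne (Ohira–Bestmann), carboxylate to the methyl ynoate, then Pd(0)/Bu3SnH syn-hydrostannation (α-stannyl enoate), iododestannylation, and Pd-catalysed Negishi coupling with (4-methylpent-3-enyl)zinc bromide with retention to give 15.
3. Step 11 (aryllithium addition beside an ester; acid-labile diol 18): competing enolisation or ester attack, or premature racemic cyclisation on work-up, are the risks. Fallback: drop the organolithium and bromide. Use boron-templated ortho-specific hydroxyalkylation of phenol 3 with enal 17 (PhB(OH)2, cat. propionic acid, benzene, Dean–Stark) to the 2-phenyl-4H-1,3,2-benzodioxaborin, release 18 by transesterification with propane-1,3-diol, and carry it into step 12.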